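**Retrosynthetic overview**

1. Target 17 ← hydrogenolysis of the four benzyl ethers of flavonol 16 ← C3–O bond by epoxidation and acid opening of flavone 14 ← 5-O-benzylation and 8-O-methylation of 5,8-dihydroxyflavone 12.
2. 12 ← O1–C8a bond: ring C is closed by conjugate addition of the enol oxygen of β-diketone 9 to the acylquinone obtained by oxidising its 2,5-dihydroxyaryl ring.
3. Feature used: the oxygens on C5 and C8 of ring A are para, so ring A is a latent 1,4-benzoquinone whose only C–H carbon, C8a, lies β to the C5 quinone carbonyl and to the C4 ketone; O1 is therefore attached by C–H etherification and the arene to be made is only pentasubstituted.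
4. 9 ← C2–C3 bond by aroylation of the enolate of acetophenone 6 with acid chloride 8; 6 ← gallacetophenone 1 by 4-O-benzylation, 3-O-methylation and Elbs hydroxylation para to the chelated phenol.
5. Ring order: rings A and B come with the starting materials; ring C is the only ring formed (step 6).

Key step: step 6

Remark: the target is achiral. The only stereocentres in the route are the two of epoxide 15, which forms as a racemate with a forced cis ring fusion and is consumed in the same step; its SMILES shows one enantiomer.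

**Route**

Step 1
Reactants: 1 gallacetophenone (2,3,4-trihydroxyacetophenone); 2 benzyl bromide
Product: 3 1-[4-(benzyloxy)-2,3-dihydroxyphenyl]ethanone
Conditions: BnBr (1.0 equiv), NaHCO3 (1.2 equiv), KI (cat.), DMF, 40 °C, N2
Reagents that add atoms: none
Why: The 4-OH, para to the acetyl group, is the most acidic phenol (the 2-OH is chelated to the carbonyl and the 3-OH is flanked on both sides), so Williamson etherification with one equivalent of benzyl bromide and a weak base should give the 4-benzyl ether.

Step 2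
Reactants: 3 1-[4-(benzyloxy)-2,3-dihydroxyphenyl]ethanone
Product: 4 1-[4-(benzyloxy)-2-hydroxy-3-methoxyphenyl]ethanone
Conditions: MeI (1.1 equiv), K2CO3 (1.1 equiv), acetone, reflux, N2
Reagents that add atoms: iodomethane, CI
Why: Of the two remaining phenols only the 3-OH is free of the carbonyl chelate, so Williamson methylation with one equivalent of MeI should stop at the 3-methyl ether, as in the classical partial methylation of gallacetophenone.

Step 3
Reactants: 4 1-[4-(benzyloxy)-2-hydroxy-3-methoxyphenyl]ethanone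
Product: 6 1-[4-(benzyloxy)-2,5-dihydroxy-3-methoxyphenyl]ethanone, via potassium aryl sulfate 5 (not isolated)
Conditions: K2S2O8 (1.1 equiv), 10% aq NaOH, pyridine, 5 °C to rt; then aq HCl, Na2SO3, 80 °C
Reagents that add atoms: potassium peroxodisulfate, [K+].[K+].[O-]S(=O)(=O)OOS(=O)(=O)[O-]
Why: Elbs persulfate oxidation, in which the phenolate of 4 attacks peroxodisulfate through C5, the only free carbon para to the phenol, to give aryl sulfate 5, whose sulfate ester is then hydrolysed by hot dilute acid while the aryl benzyl ether is expected to hold.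

Step 4
Reactants: 7 3,4-bis(benzyloxy)benzoic acid
Product: 8 3,4-bis(benzyloxy)benzoyl chloride
Conditions: (COCl)2 (1.5 equiv), DMF (cat.), CH2Cl2, 0 °C to rt; evaporate
Reagents that add atoms: oxalyl chloride, ClC(=O)C(=O)Cl
Why: Standard acid chloride formation through the chloroiminium ion from DMF and oxalyl chloride, which leaves the aryl benzyl ethers untouched.

Step 5
Reactants: 6 1-[4-(benzyloxy)-2,5-dihydroxy-3-methoxyphenyl]ethanone; 8 3,4-bis(benzyloxy)benzoyl chloride
Product: 9 1-[4-(benzyloxy)-2,5-dihydroxy-3-methoxyphenyl]-3-[3,4-bis(benzyloxy)phenyl]propane-1,3-dione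
Conditions: LiN(SiMe3)2 (4.2 equiv), THF, −78 to −10 °C, Ar; 8 (1.0 equiv), −78 °C to rt; AcOH quench
Reagents that add atoms: none
Why: Direct C-aroylation of a polylithiated o-hydroxyacetophenone (crossed Claisen condensation, the one-pot variant of the Baker–Venkataraman synthesis), in which the enolate carbon of the bis-phenoxide enolate is the most nucleophilic site toward 8 and the fourth equivalent of base takes up the acidic diketone proton so that no second acylation follows.

Step 6
Reactants: 9 1-[4-(benzyloxy)-2,5-dihydroxy-3-methoxyphenyl]-3-[3,4-bis(benzyloxy)phenyl]propane-1,3-dione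
Product: 12 7-(benzyloxy)-2-[3,4-bis(benzyloxy)phenyl]-5,8-dihydroxy-6-methoxychromen-4-one, via acylquinone 10 (not isolated), via flavone-5,8-quinone 11 (not isolated)
Conditions: Ag2O (2.5 equiv), Na2SO4, THF (0.01 M), rt, dark, Ar; filter; then aq Na2S2O4, EtOAc, rt
Reagents that add atoms: none
Why: Proposed new method: Ag2O oxidises the 2,5-dihydroxyaryl ring of 9 to the 2-acyl-1,4-benzoquinone 10, whose only ring C–H carbon (the future C8a) is β to both the side-chain ketone (future C4) and the quinone carbonyl at the future C5, and the oxygen of the enolised diketone on the aryl-bearing carbon adds to it, after which loss of the C8a proton restores aromatic ring A. The closest known reaction type is the oxidative cyclisation of 2,5-dihydroxy-2'-hydroxybenzophenones to xanthones, where a phenol oxygen adds to the acylquinone in the same oxa-Michael sense; a 1,3-diketone enol oxygen has not been shown as the nucleophile, but it is more acidic than a phenol and the Z-enol geometry holds it within reach of the acceptor carbon. Ring C closes by a 6-endo-trig attack that forms O1–C8a, whereas attack through the central diketone carbon would need a four-membered ring. No stereocentre is formed. The step needs closure at C8a and not condensation of the chelated C5 oxygen with the diketone, and this is secured because that oxygen is a quinone carbonyl as soon as oxidation has occurred, no acid is present, the other quinone carbons (C6, C7) are blocked by their alkoxy groups, and high dilution disfavours intermolecular C-addition of one diketone to another quinone. Since 10 is a stronger oxidant than the product, the hydroquinone first formed is expected to be oxidised on to flavonequinone 11 by the excess Ag2O, and the Na2S2O4 wash reduces 11 to 12.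

Step 7
Reactants: 12 7-(benzyloxy)-2-[3,4-bis(benzyloxy)phenyl]-5,8-dihydroxy-6-methoxychromen-4-one
Product: 13 7-(benzyloxy)-2-[3,4-bis(benzyloxy)phenyl]-5-hydroxy-6,8-dimethoxychromen-4-one
Conditions: MeI (1.1 equiv), K2CO3 (1.1 equiv), acetone, rt, Ar
Reagents that add atoms: iodomethane, CI
Why: The 5-OH is held in a hydrogen bond to the C4 carbonyl and is far less nucleophilic than the free 8-OH, so Williamson methylation with one equivalent of MeI should occur at O8 only, the usual selectivity of 5-hydroxyflavones.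

Step 8
Reactants: 13 7-(benzyloxy)-2-[3,4-bis(benzyloxy)phenyl]-5-hydroxy-6,8-dimethoxychromen-4-one; 2 benzyl bromide
Product: 14 5,7-bis(benzyloxy)-2-[3,4-bis(benzyloxy)phenyl]-6,8-dimethoxychromen-4-one
Conditions: BnBr (1.5 equiv), K2CO3 (3 equiv), KI (cat.), DMF, 80 °C
Reagents that add atoms: none
Why: Forcing Williamson benzylation in hot DMF with iodide catalysis is the standard way to alkylate the chelated, hindered 5-OH of a flavone, and no other group in 13 reacts under these conditions.

Step 9
Reactants: 14 5,7-bis(benzyloxy)-2-[3,4-bis(benzyloxy)phenyl]-6,8-dimethoxychromen-4-one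
Product: 16 5,7-bis(benzyloxy)-2-[3,4-bis(benzyloxy)phenyl]-3-hydroxy-6,8-dimethoxychromen-4-one, via 2,3-epoxyflavanone 15 (not isolated)
Conditions: dimethyldioxirane (acetone solution, excess), CH2Cl2, 0 °C to rt; evaporate; then p-TsOH·H2O (cat.), CH2Cl2, rt
Reagents that add atoms: dimethyldioxirane, CC1(C)OO1
Why: Dimethyldioxirane epoxidation of the C2=C3 bond is a known route from 5-alkoxyflavones to flavonols, the epoxide 15 being opened by acid at C2 to an oxocarbenium ion stabilised by O1 and the aryl group, which loses the C3 proton to give the 3-hydroxyflavone.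

Step 10
Reactants: 16 5,7-bis(benzyloxy)-2-[3,4-bis(benzyloxy)phenyl]-3-hydroxy-6,8-dimethoxychromen-4-one
Product: 17 3,5,7,3',4'-pentahydroxy-6,8-dimethoxyflavone
Conditions: H2 (1 atm), Pd/C (10% Pd on carbon), THF/MeOH, rt
Reagents that add atoms: none
Why: Catalytic hydrogenolysis over Pd/C cleaves the four aryl benzyl ethers to toluene and the free phenols, while the flavonol C2=C3 bond, part of a vinylogous ester, is not reduced under these mild conditions.

**Compound list**

1 | gallacetophenone (2,3,4-trihydroxyacetophenone) | CC(=O)c1ccc(O)c(O)c1O | starting material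
2 | benzyl bromide | BrCc1ccccc1 | starting material
3 | 1-[4-(benzyloxy)-2,3-dihydroxyphenyl]ethanone | CC(=O)c1ccc(OCc2ccccc2)c(O)c1O | intermediate
4 | 1-[4-(benzyloxy)-2-hydroxy-3-methoxyphenyl]ethanone | CC(=O)c1ccc(OCc2ccccc2)c(OC)c1O | intermediate
5 | potassium 5-acetyl-2-(benzyloxy)-4-hydroxy-3-methoxyphenyl sulfate | CC(=O)c1cc(OS(=O)(=O)[O-])c(OCc2ccccc2)c(OC)c1O.[K+] | intermediate (not isolated)
6 | 1-[4-(benzyloxy)-2,5-dihydroxy-3-methoxyphenyl]ethanone | CC(=O)c1cc(O)c(OCc2ccccc2)c(OC)c1O | intermediate
7 | 3,4-bis(benzyloxy)benzoic acid | OC(=O)c1ccc(OCc2ccccc2)c(OCc2ccccc2)c1 | starting material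
8 | 3,4-bis(benzyloxy)benzoyl chloride | ClC(=O)c1ccc(OCc2ccccc2)c(OCc2ccccc2)c1 | intermediate
9 | 1-[4-(benzyloxy)-2,5-dihydroxy-3-methoxyphenyl]-3-[3,4-bis(benzyloxy)phenyl]propane-1,3-dione | COc1c(O)c(C(=O)CC(=O)c2ccc(OCc3ccccc3)c(OCc3ccccc3)c2)cc(O)c1OCc1ccccc1 | intermediate
10 | 5-(benzyloxy)-2-{3-[3,4-bis(benzyloxy)phenyl]-3-oxopropanoyl}-6-methoxy-1,4-benzoquinone | COC1=C(OCc2ccccc2)C(=O)C=C(C(=O)CC(=O)c2ccc(OCc3ccccc3)c(OCc3ccccc3)c2)C1=O | intermediate (not isolated)
11 | 7-(benzyloxy)-2-[3,4-bis(benzyloxy)phenyl]-6-methoxychromene-4,5,8-trione | COC1=C(OCc2ccccc2)C(=O)C2=C(C1=O)C(=O)C=C(c1ccc(OCc3ccccc3)c(OCc3ccccc3)c1)O2 | intermediate (not isolated)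
12 | 7-(benzyloxy)-2-[3,4-bis(benzyloxy)phenyl]-5,8-dihydroxy-6-methoxychromen-4-one | COc1c(O)c2c(=O)cc(-c3ccc(OCc4ccccc4)c(OCc4ccccc4)c3)oc2c(O)c1OCc1ccccc1 | intermediate
13 | 7-(benzyloxy)-2-[3,4-bis(benzyloxy)phenyl]-5-hydroxy-6,8-dimethoxychromen-4-one | COc1c(O)c2c(=O)cc(-c3ccc(OCc4ccccc4)c(OCc4ccccc4)c3)oc2c(OC)c1OCc1ccccc1 | intermediate
14 | 5,7-bis(benzyloxy)-2-[3,4-bis(benzyloxy)phenyl]-6,8-dimethoxychromen-4-one | COc1c(OCc2ccccc2)c2c(=O)cc(-c3ccc(OCc4ccccc4)c(OCc4ccccc4)c3)oc2c(OC)c1OCc1ccccc1 | intermediate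
15 | rac-5,7-bis(benzyloxy)-2-[3,4-bis(benzyloxy)phenyl]-2,3-epoxy-6,8-dimethoxychroman-4-one (cis-fused epoxide, one enantiomer shown) | COc1c(OCc2ccccc2)c2C(=O)[C@H]3O[C@@]3(c3ccc(OCc4ccccc4)c(OCc4ccccc4)c3)Oc2c(OC)c1OCc1ccccc1 | intermediate (not isolated)
16 | 5,7-bis(benzyloxy)-2-[3,4-bis(benzyloxy)phenyl]-3-hydroxy-6,8-dimethoxychromen-4-one | COc1c(OCc2ccccc2)c2c(=O)c(O)c(-c3ccc(OCc4ccccc4)c(OCc4ccccc4)c3)oc2c(OC)c1OCc1ccccc1 | intermediate
17 | 3,5,7,3',4'-pentahydroxy-6,8-dimethoxyflavone | COc1c(O)c(OC)c2oc(-c3ccc(O)c(O)c3)c(O)c(=O)c2c1O | target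

**Step count**

Total steps: 10. Longest linear sequence: 9 steps (steps 1, 2, 3, 5, 6, 7, 8, 9, 10 from gallacetophenone); step 4 is a one-step side branch.

**Steps most likely to fail**

Step 6. The intramolecular O-closure may be outrun by intermolecular Michael addition of the central diketone carbon of one molecule to the quinone of another (oligomers or benzofurans), or the electron-poor quinone may decompose before it cyclises. The fallback uses known chemistry, sets out from 9 and returns to the route at 13. Compound 9 is cyclodehydrated in the ordinary sense (p-TsOH·H2O cat., toluene, 90 °C), the chelated phenol condensing with the diketone to give the regioisomeric flavone 7-(benzyloxy)-2-[3,4-bis(benzyloxy)phenyl]-6-hydroxy-8-methoxychromen-4-one F1, in which the missing ring A oxygen is now the one at C5. 2-Iodoxybenzoic acid (IBX) in DMF at rt, the known ortho-oxygenation of electron-rich phenols, should oxidise the 6-phenol at its only free ortho carbon, C5, to the ortho-quinone 7-(benzyloxy)-2-[3,4-bis(benzyloxy)phenyl]-8-methoxychromene-4,5,6-trione F2. Aqueous Na2S2O4 reduces this to 7-(benzyloxy)-2-[3,4-bis(benzyloxy)phenyl]-5,6-dihydroxy-8-methoxychromen-4-one F3. Methylation of the unchelated 6-OH (MeI, 1 equiv, K2CO3, acetone) then gives 13, since ring A of 13 carries a methoxy group on both C6 and C8, and the route continues with step 8.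

Step 9. Epoxidation of the hindered, electron-poor C2=C3 bond may be slow, so that oxidation of the benzylic C–H bonds of the four benzyl ethers or of electron-rich ring B competes, and the epoxide may open by ring contraction instead of proton loss. The fallback sets out from 14 and returns at 16. LiN(iPr)2 in THF at −78 °C deprotonates C3, the known lithiation of 5-alkoxyflavones, to give 5,7-bis(benzyloxy)-2-[3,4-bis(benzyloxy)phenyl]-3-lithio-6,8-dimethoxychromen-4-one F4. B(OMe)3 traps it as dimethyl {5,7-bis(benzyloxy)-2-[3,4-bis(benzyloxy)phenyl]-6,8-dimethoxy-4-oxochromen-3-yl}boronate F5, and oxidation of the C–B bond with H2O2 in AcOH gives 16.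

Step 3. Conversion of the chelated, poorly soluble phenolate may be low, radical over-oxidation may compete, and the benzyl ether may be partly lost during the hot acid hydrolysis of the sulfate. The fallback sets out from 4 and returns at 6. NBS in MeCN at 0 °C brominates C5 (para to the phenol, ortho to the benzyloxy group, meta to the acetyl group) to give 1-[4-(benzyloxy)-5-bromo-2-hydroxy-3-methoxyphenyl]ethanone F6. Miyaura borylation (B2pin2, PdCl2(dppf), KOAc, dioxane, 90 °C) gives 1-[4-(benzyloxy)-2-hydroxy-3-methoxy-5-(4,4,5,5-tetramethyl-1,3,2-dioxaborolan-2-yl)phenyl]ethanone F7. Mild oxidation of the C–B bond (NaBO3·4H2O, THF/H2O, rt), which is much faster than Dakin cleavage of the ketone, gives 6.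

**Further compounds**

F1 | step 6 | 7-(benzyloxy)-2-[3,4-bis(benzyloxy)phenyl]-6-hydroxy-8-methoxychromen-4-one | COc1c(OCc2ccccc2)c(O)cc2c(=O)cc(-c3ccc(OCc4ccccc4)c(OCc4ccccc4)c3)oc12
F2 | step 6 | 7-(benzyloxy)-2-[3,4-bis(benzyloxy)phenyl]-8-methoxychromene-4,5,6-trione | COC1=C(OCc2ccccc2)C(=O)C(=O)C2=C1OC(c1ccc(OCc3ccccc3)c(OCc3ccccc3)c1)=CC2=O
F3 | step 6 | 7-(benzyloxy)-2-[3,4-bis(benzyloxy)phenyl]-5,6-dihydroxy-8-methoxychromen-4-one | COc1c(OCc2ccccc2)c(O)c(O)c2c(=O)cc(-c3ccc(OCc4ccccc4)c(OCc4ccccc4)c3)oc12
F4 | step 9 | 5,7-bis(benzyloxy)-2-[3,4-bis(benzyloxy)phenyl]-3-lithio-6,8-dimethoxychromen-4-one | [Li]c1c(-c2ccc(OCc3ccccc3)c(OCc3ccccc3)c2)oc2c(OC)c(OCc3ccccc3)c(OC)c(OCc3ccccc3)c2c1=O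
F5 | step 9 | dimethyl {5,7-bis(benzyloxy)-2-[3,4-bis(benzyloxy)phenyl]-6,8-dimethoxy-4-oxochromen-3-yl}boronate | COB(OC)c1c(-c2ccc(OCc3ccccc3)c(OCc3ccccc3)c2)oc2c(OC)c(OCc3ccccc3)c(OC)c(OCc3ccccc3)c2c1=O
F6 | step 3 | 1-[4-(benzyloxy)-5-bromo-2-hydroxy-3-methoxyphenyl]ethanone | CC(=O)c1cc(Br)c(OCc2ccccc2)c(OC)c1O
F7 | step 3 | 1-[4-(benzyloxy)-2-hydroxy-3-methoxy-5-(4,4,5,5-tetramethyl-1,3,2-dioxaborolan-2-yl)phenyl]ethanone | CC(=O)c1cc(B2OC(C)(C)C(C)(C)O2)c(OCc2ccccc2)c(OC)c1O
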